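**Retrosynthetic overview**

1. Labdane numbering is used for the ring system (C4 gem-dimethyl, C5/C10 ring fusion, C8 carrying O and CH3, C9 carrying the side chain C11–C15). Target 29 ⇒ hydroxy acid 27 (formylation last) ⇒ diol 25 ⇒ dienol 24 (hydrogenation, then alcohol-to-acid oxidation).
2. 24 ⇒ 7α,8α-epoxy-6-ketone 22 (Wharton transposition moves the oxygen from C6 to C8) ⇒ trans-enone 21 ⇒ cis-fused octalone 17 (Saegusa dehydrogenation erases the temporary C8 steering centre; kinetic protonation inverts C5).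
3. Key disconnection: ring A (C1–C2–C3–C4–C5–C10) is opened at C3–C4 and C5–C10 by a retro-Diels–Alder reaction to the acyclic trienone 16. The enabling feature is that ring A is a six-membered carbocycle made of a four-carbon unit C10–C1–C2–C3 and a two-carbon unit C4–C5 (C4 carries the gem-dimethyl pair, so C4=C5 can be an isopropylidene). C5–C10 is also the fusion bond of ring B, so the other four ring-B carbons C6–C9 are the tether, and C6 next to C5 can hold a ketone that activates C4=C5 and later hands its oxygen to C8.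
4. 16 ⇒ acid 9 (Arndt–Eistert homologation, Weinreb amide/isobutenyl Grignard, enyne semi-reduction) ⇒ propargylic propanoate 6 by Ireland–Claisen rearrangement (C8–C9 bond and both tether stereocentres by 1,3-chirality transfer) ⇒ enal 4 (asymmetric alkynylation) ⇒ (S)-citronellol 1, the source of C13.
5. Ring order: rings A and B are formed together in step 11; every compound before it is acyclic.

Key step: step 11

Assumption: the ProPhenol antipode that gives the 3R carbinol in step 3 is taken to be the (S,S)-ligand; the sense would be confirmed by Mosher ester analysis on the first run and the other antipode used if needed.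

**Route**

Step 1
Reactants: 1 (S)-citronellol
Product: 2 (S)-citronellyl benzyl ether
Conditions: NaH, BnBr, Bu4NI (cat.), THF, 0 °C → rt
Reagents that add atoms: benzyl bromide, BrCc1ccccc1
Why: Williamson etherification of the primary alcohol, which leaves the 3S centre (the future C13) untouched.

Step 2
Reactants: 2 (S)-citronellyl benzyl ether
Product: 4 (2E,6S)-8-(benzyloxy)-2,6-dimethyloct-2-enal, via allylic alcohol 3 (not isolated)
Conditions: SeO2 (cat.), t-BuOOH, CH2Cl2, rt; then MnO2, CH2Cl2, rt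
Reagents that add atoms: tert-butyl hydroperoxide, CC(C)(C)OO
Why: SeO2/t-BuOOH allylic oxidation (ene reaction then [2,3] shift) is selective for the (E)-methyl group of the trisubstituted alkene, and MnO2 should take the allylic alcohol on to the (E)-enal.

Step 3
Reactants: 4 (2E,6S)-8-(benzyloxy)-2,6-dimethyloct-2-enal
Product: 5 (3R,4E,8S)-10-(benzyloxy)-4,8-dimethyl-1-(trimethylsilyl)dec-4-en-1-yn-3-ol
Conditions: HC≡CSiMe3, Me2Zn, (S,S)-ProPhenol (cat.), Ph3P=O (cat.), toluene, 0 °C
Reagents that add atoms: ethynyltrimethylsilane, C#C[Si](C)(C)C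
Why: Me2Zn/ProPhenol-catalysed enantioselective alkynylation of an α,β-unsaturated aldehyde, in which the chiral dinuclear zinc catalyst should deliver the alkynyl group to one aldehyde face and set the carbinol as 3R independently of the remote 8S centre.

Step 4
Reactants: 5 (3R,4E,8S)-10-(benzyloxy)-4,8-dimethyl-1-(trimethylsilyl)dec-4-en-1-yn-3-ol
Product: 6 (3R,4E,8S)-10-(benzyloxy)-4,8-dimethyl-1-(trimethylsilyl)dec-4-en-1-yn-3-yl propanoate
Conditions: (EtCO)2O, Et3N, DMAP (cat.), CH2Cl2, 0 °C → rt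
Reagents that add atoms: propanoic anhydride, CCC(=O)OC(=O)CC
Why: DMAP-catalysed O-acylation, which breaks no bond at the carbinol carbon and so retains its configuration.

Step 5
Reactants: 6 (3R,4E,8S)-10-(benzyloxy)-4,8-dimethyl-1-(trimethylsilyl)dec-4-en-1-yn-3-yl propanoate
Product: 9 (2R,3S,4E)-3-[(3S)-5-(benzyloxy)-3-methylpentyl]-2,4-dimethyl-7-(trimethylsilyl)hept-4-en-6-ynoic acid, via silyl ketene acetal 7 (not isolated), via trimethylsilyl ester 8 (not isolated)
Conditions: LiN(iPr)2, THF, −78 °C; Me3SiCl; → rt then 40 °C; 1 M HCl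
Reagents that add atoms: none
Why: Ireland–Claisen rearrangement, in which LiN(iPr)2 in THF gives the (E)-silyl ketene acetal that rearranges through a chair with the alkynyl substituent equatorial, the side chain on the (E)-alkene terminus equatorial and the enolate methyl axial, so the 3R carbinol chirality should be relayed to the new 2R and 3S centres and to the (E)-enyne, while the silylated alkyne terminus blocks the competing propargylic [3,3] shift.

Step 6
Reactants: 9 (2R,3S,4E)-3-[(3S)-5-(benzyloxy)-3-methylpentyl]-2,4-dimethyl-7-(trimethylsilyl)hept-4-en-6-ynoic acid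
Product: 11 (3R,4S,5E)-4-[(3S)-5-(benzyloxy)-3-methylpentyl]-1-diazo-3,5-dimethyl-8-(trimethylsilyl)oct-5-en-7-yn-2-one, via acid chloride 10 (not isolated)
Conditions: (COCl)2, DMF (cat.), CH2Cl2, 0 °C → rt; then CH2N2, Et2O, 0 °C
Reagents that add atoms: diazomethane, C=[N+]=[N-]
Why: First half of an Arndt–Eistert homologation (acylation of diazomethane by the acid chloride), run without amine base so that the α-stereocentre is not lost through ketene formation.

Step 7
Reactants: 11 (3R,4S,5E)-4-[(3S)-5-(benzyloxy)-3-methylpentyl]-1-diazo-3,5-dimethyl-8-(trimethylsilyl)oct-5-en-7-yn-2-one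
Product: 13 (3S,4S,5E)-4-[(3S)-5-(benzyloxy)-3-methylpentyl]-N-methoxy-N,3,5-trimethyl-8-(trimethylsilyl)oct-5-en-7-ynamide, via ketene 12 (not isolated)
Conditions: PhCO2Ag (cat.), Et3N, MeNHOMe, THF, −25 °C → rt, dark
Reagents that add atoms: N,O-dimethylhydroxylamine, CNOC
Why: Silver-catalysed Wolff rearrangement with retention at the migrating stereocentre, the ketene being trapped by the hydroxylamine to give the one-carbon-homologated Weinreb amide (the descriptor changes from R to S only through the priority rules).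

Step 8
Reactants: 13 (3S,4S,5E)-4-[(3S)-5-(benzyloxy)-3-methylpentyl]-N-methoxy-N,3,5-trimethyl-8-(trimethylsilyl)oct-5-en-7-ynamide
Product: 14 (6S,7S,8E)-7-[(3S)-5-(benzyloxy)-3-methylpentyl]-2,6,8-trimethyl-11-(trimethylsilyl)undeca-2,8-dien-10-yn-4-one
Conditions: Me2C=CHMgBr, THF, 0 °C; then 1 M HCl, 0 °C
Reagents that add atoms: 2-methylprop-1-enylmagnesium bromide, CC(C)=C[Mg]Br
Why: Weinreb ketone synthesis, in which mono-addition of the alkenyl Grignard reagent to the N-methoxy-N-methylamide should give the β,β-dimethyl enone without over-addition.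

Step 9
Reactants: 14 (6S,7S,8E)-7-[(3S)-5-(benzyloxy)-3-methylpentyl]-2,6,8-trimethyl-11-(trimethylsilyl)undeca-2,8-dien-10-yn-4-one
Product: 15 (6S,7S,8E)-7-[(3S)-5-(benzyloxy)-3-methylpentyl]-2,6,8-trimethylundeca-2,8-dien-10-yn-4-one
Conditions: K2CO3, MeOH, rt
Reagents that add atoms: none
Why: Methanolysis of the alkynyl C–Si bond (protodesilylation) under carbonate conditions too mild to disturb the stereocentres β and γ to the ketone.

Step 10
Reactants: 15 (6S,7S,8E)-7-[(3S)-5-(benzyloxy)-3-methylpentyl]-2,6,8-trimethylundeca-2,8-dien-10-yn-4-one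
Product: 16 (6S,7S,8E)-7-[(3S)-5-(benzyloxy)-3-methylpentyl]-2,6,8-trimethylundeca-2,8,10-trien-4-one
Conditions: H2 (1 atm), Pd/CaCO3 poisoned with Pb(OAc)2 (Lindlar catalyst), quinoline, EtOAc, rt
Reagents that add atoms: none
Why: Lindlar semi-hydrogenation of the terminal alkyne of the conjugated enyne should give the vinyl terminus of the (E)-diene, the trisubstituted alkenes and the benzyl ether being inert to the poisoned catalyst.

Step 11
Reactants: 16 (6S,7S,8E)-7-[(3S)-5-(benzyloxy)-3-methylpentyl]-2,6,8-trimethylundeca-2,8,10-trien-4-one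
Product: 17 (3S,4S,4aR,8aR)-4-[(3S)-5-(benzyloxy)-3-methylpentyl]-3,4a,8,8-tetramethyl-3,4,4a,7,8,8a-hexahydronaphthalen-1(2H)-one (cis-fused; labdane positions 5β-H, 8β-CH3, 9β side chain, 10β-CH3, 6-oxo, 1-ene)
Conditions: Me2AlCl, CH2Cl2, −78 → −20 °C; aq. KNaC4H4O6 work-up
Reagents that add atoms: none
Why: Me2AlCl-promoted type 1 intramolecular Diels–Alder reaction of a deca-1,7,9-trien-3-one (closest precedent: Lewis-acid-promoted cyclisations of tether-ketone decatrienones to cis-fused octalones), expected to run through a strongly asynchronous, polarised transition state in which the free diene CH2 terminus bonds to the β-carbon of the aluminium-complexed s-cis enone (creating the gem-dimethyl carbon C4) ahead of the bond from the α-carbon C5 to the methyl-bearing diene terminus C10, so that matched polarity at low temperature overcomes the hindrance and avoids the 1,5-hydrogen shift open to the (Z)-methyl diene on heating. Ring A is closed as the cyclohexene of the [4+2] event, and ring B is closed by the same C5–C10 bond across the four-carbon tether C6–C9 in a chair-like six-membered array with the tether carbonyl endo. C10 is controlled by the two tether stereocentres: the C8 methyl stays equatorial on the tether chair, because the flipped chair would place it syn-axial to the axial diene carbon C1, and this holds the C9 side chain axial and exposes the diene face that puts the C10 methyl cis to the side chain. C5 is fixed by the endo mode and so should emerge cis to the C10 methyl (cis-fused), which is accepted here and corrected in step 13. The step therefore needs endo over exo closure and one diene face over the other; the first is secured by the in-tether ketone under Lewis acid activation, the second by the equatorial C8 methyl, and regiochemistry is fixed by the tether.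

Step 12
Reactants: 17 (3S,4S,4aR,8aR)-4-[(3S)-5-(benzyloxy)-3-methylpentyl]-3,4a,8,8-tetramethyl-3,4,4a,7,8,8a-hexahydronaphthalen-1(2H)-one
Product: 19 (4S,4aR,8aR)-4-[(3S)-5-(benzyloxy)-3-methylpentyl]-3,4a,8,8-tetramethyl-4a,7,8,8a-tetrahydronaphthalen-1(4H)-one, via silyl enol ether 18 (not isolated)
Conditions: LiN(SiMe3)2, Me3SiCl, THF, −78 °C; then Pd(OAc)2, MeCN, rt
Reagents that add atoms: none
Why: Saegusa–Ito dehydrogenation, in which kinetic enolisation occurs at the CH2 flank (the other α-position is a methine between two quaternary carbons and has no β-hydrogen) and Pd(OAc)2 should convert the silyl enol ether into the β-methyl enone, erasing the temporary C8 stereocentre.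

Step 13
Reactants: 19 (4S,4aR,8aR)-4-[(3S)-5-(benzyloxy)-3-methylpentyl]-3,4a,8,8-tetramethyl-4a,7,8,8a-tetrahydronaphthalen-1(4H)-one
Product: 21 (4S,4aR,8aS)-4-[(3S)-5-(benzyloxy)-3-methylpentyl]-3,4a,8,8-tetramethyl-4a,7,8,8a-tetrahydronaphthalen-1(4H)-one (trans-fused), via lithium dienolate 20 (not isolated)
Conditions: LiN(iPr)2, THF, −78 → −40 °C; then AcOH in THF, −78 °C
Reagents that add atoms: none
Why: Kinetic α′-deprotonation and diastereoselective kinetic protonation: in the cross-conjugated dienolate the C10 methyl (and the syn C4 methyl) must stand perpendicular to the enolate plane because the other two substituents of C10 are tied back into rings A and B, so C-protonation at C5 should occur on the opposite face and give the trans-fused enone, as in the axial protonations that set trans ring fusions after dissolving-metal reductions.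

Step 14
Reactants: 21 (4S,4aR,8aS)-4-[(3S)-5-(benzyloxy)-3-methylpentyl]-3,4a,8,8-tetramethyl-4a,7,8,8a-tetrahydronaphthalen-1(4H)-one
Product: 22 α-epoxide of enone 21 (oxirane oxygen on the face opposite the angular methyl; labdane positions 7α,8α-epoxy-6-oxo, 8β-CH3, 5α-H)
Conditions: 30% H2O2, NaOH (cat.), MeOH, 0 °C
Reagents that add atoms: hydrogen peroxide, OO
Why: Weitz–Scheffer nucleophilic epoxidation of a β-methyl cyclohexenone (compare isophorone oxide), in which hydroperoxide should add to C8 on the face anti to the axial C10 methyl that is 1,3 to it, so that ring closure gives the α-epoxide and fixes C8 with oxygen α and methyl β, low temperature and catalytic base limiting enolisation at C5.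

Step 15
Reactants: 22 α-epoxide of enone 21
Product: 24 (1R,2R,4aS,8aS)-1-[(3S)-5-(benzyloxy)-3-methylpentyl]-2,5,5,8a-tetramethyl-1,2,4a,5,6,8a-hexahydronaphthalen-2-ol, via epoxy hydrazone 23 (not isolated)
Conditions: N2H4·H2O, AcOH (cat.), MeOH, 0 °C → rt
Reagents that add atoms: none
Why: Wharton transposition, in which the hydrazone of the α,β-epoxy ketone fragments with loss of N2 to the allylic alcohol, removing the C6 oxygen while the tertiary C8–O bond, never broken, keeps the α-configuration set in step 14.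

Step 16
Reactants: 24 (1R,2R,4aS,8aS)-1-[(3S)-5-(benzyloxy)-3-methylpentyl]-2,5,5,8a-tetramethyl-1,2,4a,5,6,8a-hexahydronaphthalen-2-ol
Product: 25 (1R,2R,4aS,8aS)-1-[(3S)-5-hydroxy-3-methylpentyl]-2,5,5,8a-tetramethyldecahydronaphthalen-2-ol
Conditions: H2 (1 atm), Pd/C, EtOAc, rt
Reagents that add atoms: none
Why: Heterogeneous catalytic hydrogenation should saturate both disubstituted ring alkenes (no new stereocentre arises) and hydrogenolyse the benzyl ether in the same operation.

Step 17
Reactants: 25 (1R,2R,4aS,8aS)-1-[(3S)-5-hydroxy-3-methylpentyl]-2,5,5,8a-tetramethyldecahydronaphthalen-2-ol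
Product: 27 (3S)-5-[(1R,2R,4aS,8aS)-2-hydroxy-2,5,5,8a-tetramethyldecahydronaphthalen-1-yl]-3-methylpentanoic acid, via hydroxy aldehyde 26 (not isolated)
Conditions: TEMPO (cat.), PhI(OAc)2, MeCN/H2O 1:1, rt
Reagents that add atoms: water, O
Why: Oxoammonium (TEMPO/PhI(OAc)2) oxidation of the primary alcohol through the aldehyde to the carboxylic acid, the tertiary alcohol being inert to this oxidant.

Step 18
Reactants: 27 (3S)-5-[(1R,2R,4aS,8aS)-2-hydroxy-2,5,5,8a-tetramethyldecahydronaphthalen-1-yl]-3-methylpentanoic acid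
Product: 29 (3S)-5-[(1R,2R,4aS,8aS)-2-(formyloxy)-2,5,5,8a-tetramethyldecahydronaphthalen-1-yl]-3-methylpentanoic acid, via mixed formic anhydride 28 (not isolated)
Conditions: HCO2COCH3 (acetic formic anhydride), pyridine, CH2Cl2, 0 °C → rt; then H2O
Reagents that add atoms: acetic formic anhydride, CC(=O)OC=O
Why: O-Formylation of the hindered tertiary alcohol by the small formyl group of the mixed anhydride, the carboxyl group being transiently converted into its mixed formic anhydride, which should hydrolyse on aqueous work-up while the tertiary formate survives.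

**Compound list**

1 | (S)-citronellol, (3S)-3,7-dimethyloct-6-en-1-ol | C[C@@H](CCC=C(C)C)CCO | starting material
2 | (S)-citronellyl benzyl ether | C[C@@H](CCC=C(C)C)CCOCc1ccccc1 | intermediate
3 | (2E,6S)-8-(benzyloxy)-2,6-dimethyloct-2-en-1-ol | OC/C(C)=C/CC[C@H](C)CCOCc1ccccc1 | intermediate
4 | (2E,6S)-8-(benzyloxy)-2,6-dimethyloct-2-enal | O=C/C(C)=C/CC[C@H](C)CCOCc1ccccc1 | intermediate
5 | (3R,4E,8S)-10-(benzyloxy)-4,8-dimethyl-1-(trimethylsilyl)dec-4-en-1-yn-3-ol | C[Si](C)(C)C#C[C@H](O)/C(C)=C/CC[C@H](C)CCOCc1ccccc1 | intermediate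
6 | (3R,4E,8S)-10-(benzyloxy)-4,8-dimethyl-1-(trimethylsilyl)dec-4-en-1-yn-3-yl propanoate | C[Si](C)(C)C#C[C@H](OC(=O)CC)/C(C)=C/CC[C@H](C)CCOCc1ccccc1 | intermediate
7 | (E)-trimethylsilyl ketene acetal of 6 (enolate methyl cis to the allylic oxygen) | C/C=C(/O[Si](C)(C)C)O[C@@H](C#C[Si](C)(C)C)/C(C)=C/CC[C@H](C)CCOCc1ccccc1 | intermediate
8 | trimethylsilyl ester of acid 9 | C[C@@H](C(=O)O[Si](C)(C)C)[C@H](CC[C@H](C)CCOCc1ccccc1)/C(C)=C/C#C[Si](C)(C)C | intermediate
9 | (2R,3S,4E)-3-[(3S)-5-(benzyloxy)-3-methylpentyl]-2,4-dimethyl-7-(trimethylsilyl)hept-4-en-6-ynoic acid | C[C@@H](C(=O)O)[C@H](CC[C@H](C)CCOCc1ccccc1)/C(C)=C/C#C[Si](C)(C)C | intermediate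
10 | acid chloride of 9 | C[C@@H](C(=O)Cl)[C@H](CC[C@H](C)CCOCc1ccccc1)/C(C)=C/C#C[Si](C)(C)C | intermediate
11 | (3R,4S,5E)-4-[(3S)-5-(benzyloxy)-3-methylpentyl]-1-diazo-3,5-dimethyl-8-(trimethylsilyl)oct-5-en-7-yn-2-one | C[C@@H](C(=O)C=[N+]=[N-])[C@H](CC[C@H](C)CCOCc1ccccc1)/C(C)=C/C#C[Si](C)(C)C | intermediate
12 | ketene from Wolff rearrangement of 11 | C[C@@H](C=C=O)[C@H](CC[C@H](C)CCOCc1ccccc1)/C(C)=C/C#C[Si](C)(C)C | intermediate
13 | (3S,4S,5E)-4-[(3S)-5-(benzyloxy)-3-methylpentyl]-N-methoxy-N,3,5-trimethyl-8-(trimethylsilyl)oct-5-en-7-ynamide | C[C@@H](CC(=O)N(C)OC)[C@H](CC[C@H](C)CCOCc1ccccc1)/C(C)=C/C#C[Si](C)(C)C | intermediate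
14 | (6S,7S,8E)-7-[(3S)-5-(benzyloxy)-3-methylpentyl]-2,6,8-trimethyl-11-(trimethylsilyl)undeca-2,8-dien-10-yn-4-one | C[C@@H](CC(=O)C=C(C)C)[C@H](CC[C@H](C)CCOCc1ccccc1)/C(C)=C/C#C[Si](C)(C)C | intermediate
15 | (6S,7S,8E)-7-[(3S)-5-(benzyloxy)-3-methylpentyl]-2,6,8-trimethylundeca-2,8-dien-10-yn-4-one | C[C@@H](CC(=O)C=C(C)C)[C@H](CC[C@H](C)CCOCc1ccccc1)/C(C)=C/C#C | intermediate
16 | (6S,7S,8E)-7-[(3S)-5-(benzyloxy)-3-methylpentyl]-2,6,8-trimethylundeca-2,8,10-trien-4-one | C[C@@H](CC(=O)C=C(C)C)[C@H](CC[C@H](C)CCOCc1ccccc1)/C(C)=C/C=C | intermediate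
17 | (3S,4S,4aR,8aR)-4-[(3S)-5-(benzyloxy)-3-methylpentyl]-3,4a,8,8-tetramethyl-3,4,4a,7,8,8a-hexahydronaphthalen-1(2H)-one (cis-fused) | C[C@@H](CC[C@@H]1[C@@]2(C)C=CCC(C)(C)[C@H]2C(=O)C[C@@H]1C)CCOCc1ccccc1 | intermediate
18 | trimethylsilyl enol ether of 17 (C1(OSiMe3)=C2 of the naphthalenone) | C[C@@H](CC[C@@H]1[C@@]2(C)C=CCC(C)(C)[C@H]2C(O[Si](C)(C)C)=C[C@@H]1C)CCOCc1ccccc1 | intermediate
19 | (4S,4aR,8aR)-4-[(3S)-5-(benzyloxy)-3-methylpentyl]-3,4a,8,8-tetramethyl-4a,7,8,8a-tetrahydronaphthalen-1(4H)-one (cis-fused enone) | C[C@@H](CC[C@@H]1[C@@]2(C)C=CCC(C)(C)[C@H]2C(=O)C=C1C)CCOCc1ccccc1 | intermediate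
20 | cross-conjugated lithium dienolate of 19 (C8a=C1(OLi)–C2=C3) | C[C@@H](CC[C@@H]1[C@@]2(C)C=CCC(C)(C)C2=C(O[Li])C=C1C)CCOCc1ccccc1 | intermediate
21 | (4S,4aR,8aS)-4-[(3S)-5-(benzyloxy)-3-methylpentyl]-3,4a,8,8-tetramethyl-4a,7,8,8a-tetrahydronaphthalen-1(4H)-one (trans-fused enone) | C[C@@H](CC[C@@H]1[C@@]2(C)C=CCC(C)(C)[C@@H]2C(=O)C=C1C)CCOCc1ccccc1 | intermediate
22 | α-epoxide of enone 21 (labdane positions 7α,8α-epoxy-6-oxo, 8β-CH3, 5α-H) | C[C@@H](CC[C@@H]1[C@@]2(C)C=CCC(C)(C)[C@@H]2C(=O)[C@H]3O[C@@]13C)CCOCc1ccccc1 | intermediate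
23 | hydrazone of epoxy ketone 22 | C[C@@H](CC[C@@H]1[C@@]2(C)C=CCC(C)(C)[C@@H]2C(=NN)[C@H]3O[C@@]13C)CCOCc1ccccc1 | intermediate
24 | (1R,2R,4aS,8aS)-1-[(3S)-5-(benzyloxy)-3-methylpentyl]-2,5,5,8a-tetramethyl-1,2,4a,5,6,8a-hexahydronaphthalen-2-ol | C[C@@H](CC[C@@H]1[C@@]2(C)C=CCC(C)(C)[C@@H]2C=C[C@@]1(C)O)CCOCc1ccccc1 | intermediate
25 | (1R,2R,4aS,8aS)-1-[(3S)-5-hydroxy-3-methylpentyl]-2,5,5,8a-tetramethyldecahydronaphthalen-2-ol | C[C@@H](CC[C@@H]1[C@@]2(C)CCCC(C)(C)[C@@H]2CC[C@@]1(C)O)CCO | intermediate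
26 | (3S)-5-[(1R,2R,4aS,8aS)-2-hydroxy-2,5,5,8a-tetramethyldecahydronaphthalen-1-yl]-3-methylpentanal | C[C@@H](CC[C@@H]1[C@@]2(C)CCCC(C)(C)[C@@H]2CC[C@@]1(C)O)CC=O | intermediate
27 | (3S)-5-[(1R,2R,4aS,8aS)-2-hydroxy-2,5,5,8a-tetramethyldecahydronaphthalen-1-yl]-3-methylpentanoic acid | C[C@@H](CC[C@@H]1[C@@]2(C)CCCC(C)(C)[C@@H]2CC[C@@]1(C)O)CC(=O)O | intermediate
28 | mixed formic anhydride of target 29 | C[C@@H](CC[C@@H]1[C@@]2(C)CCCC(C)(C)[C@@H]2CC[C@@]1(C)OC=O)CC(=O)OC=O | intermediate
29 | (3S)-5-[(1R,2R,4aS,8aS)-2-(formyloxy)-2,5,5,8a-tetramethyldecahydronaphthalen-1-yl]-3-methylpentanoic acid | C[C@@H](CC[C@@H]1[C@@]2(C)CCCC(C)(C)[C@@H]2CC[C@@]1(C)OC=O)CC(=O)O | target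

**Totals**

Total step count: 18. Longest linear sequence: 18 steps, from (S)-citronellol 1.

**Steps most likely to fail**

Step 11. Endo selectivity may be lost (exo closure through the alternative tether arrangement would deliver the C10 epimer), or the aluminium Lewis acid may ionise and oligomerise the electron-rich diene before cyclisation. The fallback sets out from 16 and comes back at 17. Trienone 16 is treated with 1,2-bis(trimethylsiloxy)ethane and catalytic Me3SiOTf in CH2Cl2 at −78 °C. The triene dioxolane F1 forms in the flask, ionises to the 2-alkoxyallyl cation and undergoes the ionic (Gassman-type) [4+2] closure, which runs through a compact, endo-selective cation–diene array, to the cycloadduct dioxolane F2. Aqueous HCl in THF then releases ketone 17.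

Step 13. Facial leakage in the C-protonation, or re-equilibration towards the cis-fused enone during the quench, may leave a mixture at C5. The fallback sets out from 19 and comes back at 25, replacing steps 13 to 16, and sets C5 by hydrogenation instead of protonation. KN(SiMe3)2 and PhNTf2 convert 19 into the cross-conjugated dienyl triflate F3, in which C5 is sp2. Reduction with HCO2H/Bu3N under Pd(OAc)2/PPh3 catalysis gives the ring-B diene F4. Buffered m-CPBA epoxidises the less hindered trisubstituted double bond (C7=C8) from the α-face to the vinyl epoxide F5. LiAlH4 opens this at the allylic CH to the tertiary alcohol F6. Hydrogenation over Pd/C then adds hydrogen to the C5=C6 alkene from the face opposite the C10 methyl, as in the reduction of 5-ene steroids, saturates ring A and cleaves the benzyl ether to give diol 25.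

Step 15. Hydrazone formation at the hindered carbonyl may be incomplete, or the intermediate may decompose non-productively instead of fragmenting, which is common for fully substituted epoxides. The fallback sets out from 22 and comes back at 25. Reductive opening of the epoxy ketone with NaBH4/(PhSe)2/AcOH in EtOH gives the β-hydroxy ketone F7. TsNHNH2 converts it into the tosylhydrazone F8. Catecholborane followed by NaOAc·3H2O reduces this to the methylene compound F9. Hydrogenation under the conditions of step 16 gives 25.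

Further compounds
F1 | step 11 | ethylene ketal (1,3-dioxolane) of trienone 16 | C[C@@H](CC1(OCCO1)C=C(C)C)[C@H](CC[C@H](C)CCOCc1ccccc1)/C(C)=C/C=C
F2 | step 11 | ethylene ketal (1,3-dioxolane) of cis-fused octalone 17 | C[C@@H](CC[C@@H]1[C@@]2(C)C=CCC(C)(C)[C@H]2C3(OCCO3)C[C@@H]1C)CCOCc1ccccc1
F3 | step 13 | cross-conjugated dienyl triflate of 19 (C8a=C1(OTf)–C2=C3) | C[C@@H](CC[C@@H]1[C@@]2(C)C=CCC(C)(C)C2=C(OS(=O)(=O)C(F)(F)F)C=C1C)CCOCc1ccccc1
F4 | step 13 | triene from reduction of F3 (labdane 1,5,7-triene, 15-benzyl ether) | C[C@@H](CC[C@@H]1[C@@]2(C)C=CCC(C)(C)C2=CC=C1C)CCOCc1ccccc1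
F5 | step 13 | 7α,8α-epoxide of F4 (vinyl epoxide) | C[C@@H](CC[C@@H]1[C@@]2(C)C=CCC(C)(C)C2=C[C@H]3O[C@@]13C)CCOCc1ccccc1
F6 | step 13 | labda-1,5-dien-8α-ol 15-benzyl ether | C[C@@H](CC[C@@H]1[C@@]2(C)C=CCC(C)(C)C2=CC[C@@]1(C)O)CCOCc1ccccc1
F7 | step 15 | 8α-hydroxy-6-ketone from reductive opening of 22 | C[C@@H](CC[C@@H]1[C@@]2(C)C=CCC(C)(C)[C@@H]2C(=O)C[C@@]1(C)O)CCOCc1ccccc1
F8 | step 15 | tosylhydrazone of F7 | C[C@@H](CC[C@@H]1[C@@]2(C)C=CCC(C)(C)[C@@H]2C(=NNS(=O)(=O)c3ccc(C)cc3)C[C@@]1(C)O)CCOCc1ccccc1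
F9 | step 15 | labd-1-en-8α-ol 15-benzyl ether | C[C@@H](CC[C@@H]1[C@@]2(C)C=CCC(C)(C)[C@@H]2CC[C@@]1(C)O)CCOCc1ccccc1
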